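## Retrosynthetic overview

1. The last C–C bond is the central 6′,6″-biaryl bond. It is made without an oxidant from a quinol acetate (electrophile, tetrahydroisoquinoline half) and a free 1-naphthol (nucleophile, dihydroisoquinoline half), followed by one global BCl3 deprotection.
2. Both isoquinoline–naphthalene bonds come from 1,2-addition of an aryllithium to the C-1 carbonyl of the same quinone, 5-methoxy-7-methyl-1,4-naphthoquinone. One adduct is kept as the quinol acetate and the other is reduced to the naphthol.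
3. Both nitrogen rings come from a Beckmann C-to-N 1,2-shift of an (R)-α-methyl ketone with retention. The nitrilium ion closes the ring on the resorcinol nucleus, and a trans reduction follows in one half only.
4. The (R)-ketones come from Ir C–H borylation of a resorcinol diether, then Rh-catalysed conjugate arylation of 3-methylbut-3-en-2-one with enantioselective protonation.
5. Ring order: the naphthoquinone is built first (Diels–Alder, ring A onto benzoquinone). The heterocycle precedes the biaryl bond in the tetrahydroisoquinoline half, and the biaryl bond precedes the heterocycle in the dihydroisoquinoline half.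

Assumption: the SMILES fixes only the three stereocentres (1R,3R and 3R). The two hindered isoquinoline–naphthalene axes are not encoded, so they form without control and the atropo-diastereomers are separated by chromatography at 31 and at 34; the central axis rotates freely.

## Route

Step 1
Reactants: 1 methyl 3-methylbut-2-enoate
Product: 2 [(1-methoxy-3-methylbuta-1,3-dien-1-yl)oxy]trimethylsilane
Conditions: LiN(iPr)2 (1.1 equiv), THF, −78 °C; Me3SiCl (1.2 equiv), −78 °C → rt
Reagents that add atoms: chlorotrimethylsilane, C[Si](C)(C)Cl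
Why: Kinetic gamma-deprotonation of the senecioate and O-silylation of the extended enolate (silyl ketene acetal formation) give the electron-rich 1,1-dioxygenated diene.

Step 2
Reactants: 2 [(1-methoxy-3-methylbuta-1,3-dien-1-yl)oxy]trimethylsilane, 3 1,4-benzoquinone
Product: 5 5-hydroxy-7-methylnaphthalene-1,4-dione (7-methyljuglone), via cycloadduct 4 (not isolated)
Conditions: 3 (2.2 equiv), CH2Cl2, −20 °C → rt; then dilute aq HCl/THF, rt
Reagents that add atoms: none
Why: The Diels–Alder reaction with the symmetrical quinone raises no regiochemical question, and loss of methanol, enolisation, oxidation by the second equivalent of 3 and acidic desilylation aromatise ring A to the juglone.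

Step 3
Reactants: 5 5-hydroxy-7-methylnaphthalene-1,4-dione
Product: 6 5-methoxy-7-methylnaphthalene-1,4-dione
Conditions: MeI (5 equiv), Ag2O (1.5 equiv), CH2Cl2, rt, dark
Reagents that add atoms: iodomethane, CI
Why: Williamson-type O-methylation under neutral Ag2O conditions is the standard way to etherify the chelated peri-hydroxyl of a juglone without base damage to the quinone.

Step 4
Reactants: 7 resorcinol
Product: 8 1,3-diisopropoxybenzene
Conditions: 2-bromopropane (3 equiv), K2CO3 (3 equiv), DMF, 70 °C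
Reagents that add atoms: 2-bromopropane, CC(C)Br
Why: This is a double Williamson ether synthesis, and the isopropyl ethers withstand organolithiums and acid yet fall to BCl3 at the end.

Step 5
Reactants: 8 1,3-diisopropoxybenzene
Product: 9 2-(3,5-diisopropoxyphenyl)-4,4,5,5-tetramethyl-1,3,2-dioxaborolane
Conditions: [Ir(OMe)(cod)]2 (1 mol %), dtbpy (2 mol %), B2pin2 (1.0 equiv), MTBE, 70 °C
Reagents that add atoms: bis(pinacolato)diboron, CC1(C)OB(OC1(C)C)B1OC(C)(C)C(C)(C)O1
Why: Sterically controlled iridium-catalysed aromatic C–H borylation takes C-5, the only C–H bond without an ortho substituent.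

Step 6
Reactants: 9 2-(3,5-diisopropoxyphenyl)-4,4,5,5-tetramethyl-1,3,2-dioxaborolane, 10 3-methylbut-3-en-2-one
Product: 11 (R)-4-(3,5-diisopropoxyphenyl)-3-methylbutan-2-one
Conditions: [Rh(OH)(binap)]2 (2.5 mol %, ligand enantiomer chosen for (R)-11), 10 (2.5 equiv), 2-methoxyphenol (1.0 equiv), H2O (2 equiv), dioxane, 45 °C
Reagents that add atoms: none
Why: Proposed new method: Hayashi–Miyaura-type arylrhodation of the 1,1-disubstituted enone puts the aryl group on the CH2 terminus and leaves an oxa-pi-allyl rhodium enolate whose alpha-carbon is protonated by the phenol donor inside the BINAP pocket, which sets the R centre while the near-neutral medium keeps the alpha-methyl ketone from epimerising; the closest known reaction type is rhodium-catalysed conjugate addition with enantioselective protonation of alpha-substituted acrylates and dehydroamino esters, not yet shown for alpha-alkyl vinyl ketones.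

Step 7
Reactants: 11 (R)-4-(3,5-diisopropoxyphenyl)-3-methylbutan-2-one
Product: 14 (R)-6,8-diisopropoxy-1,3-dimethyl-3,4-dihydroisoquinoline, via oxime O-sulfonic acid 12 (not isolated), via nitrilium hydrogensulfate 13 (not isolated)
Conditions: H2NOSO3H (1.2 equiv), 4 Å sieves, (CF3)2CHOH, 0 → 45 °C; aq NaHCO3
Reagents that add atoms: hydroxylamine-O-sulfonic acid, NOS(=O)(=O)O
Why: This is a Beckmann rearrangement with Bischler–Napieralski-type capture, in which condensation gives the oxime O-sulfonate (E favoured, E and Z equilibrate in acid and the secondary carbon migrates far faster than methyl), ionisation in the fluoroalcohol drives the 1,2-shift of the stereogenic carbon from C to N with retention, and the nitrilium ion closes onto the ortho carbon activated by both ether groups.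

Step 8
Reactants: 14 (R)-6,8-diisopropoxy-1,3-dimethyl-3,4-dihydroisoquinoline
Product: 15 (1R,3R)-6,8-diisopropoxy-1,3-dimethyl-1,2,3,4-tetrahydroisoquinoline
Conditions: AlMe3 (2 equiv), LiAlH4 (2 equiv), THF, −78 → 0 °C; aq NaOH
Reagents that add atoms: none
Why: In this diastereoselective imine reduction AlMe3 sits on nitrogen and the hydride enters C-1 from the face of the C-3 methyl group, the established route to the trans (1R,3R) series (about 9:1, minor cis isomer removed by chromatography).

Step 9
Reactants: 15 (1R,3R)-6,8-diisopropoxy-1,3-dimethyl-1,2,3,4-tetrahydroisoquinoline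
Product: 16 tert-butyl (1R,3R)-6,8-diisopropoxy-1,3-dimethyl-3,4-dihydroisoquinoline-2(1H)-carboxylate
Conditions: Boc2O (1.5 equiv), Et3N, THF, 50 °C
Reagents that add atoms: di-tert-butyl dicarbonate, CC(C)(C)OC(=O)OC(=O)OC(C)(C)C
Why: Carbamate protection removes the N–H proton before the organolithium step and shields the amine from NBS.

Step 10
Reactants: 16 tert-butyl (1R,3R)-6,8-diisopropoxy-1,3-dimethyl-3,4-dihydroisoquinoline-2(1H)-carboxylate
Product: 17 tert-butyl (1R,3R)-5-bromo-6,8-diisopropoxy-1,3-dimethyl-3,4-dihydroisoquinoline-2(1H)-carboxylate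
Conditions: NBS (1.0 equiv), MeCN, −10 °C, dark
Reagents that add atoms: N-bromosuccinimide, O=C1CCC(=O)N1Br
Why: Electrophilic aromatic bromination goes to C-5, ortho and para to the two ether groups, because the equally activated C-7 is shielded by two isopropoxy groups.

Step 11
Reactants: 17 tert-butyl (1R,3R)-5-bromo-6,8-diisopropoxy-1,3-dimethyl-3,4-dihydroisoquinoline-2(1H)-carboxylate, 6 5-methoxy-7-methylnaphthalene-1,4-dione
Product: 20 tert-butyl (1R,3R)-5-(1-acetoxy-5-methoxy-7-methyl-4-oxo-1,4-dihydronaphthalen-1-yl)-6,8-diisopropoxy-1,3-dimethyl-3,4-dihydroisoquinoline-2(1H)-carboxylate (both epimers at the acetoxy carbon), via aryllithium 18 (not isolated), via lithium quinolate 19 (not isolated)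
Conditions: t-BuLi (2.1 equiv), THF, −78 °C; cannulate into 6 (1.2 equiv), THF, −78 °C; Ac2O (1.5 equiv), −78 → 0 °C
Reagents that add atoms: acetic anhydride, CC(=O)OC(C)=O
Why: Bromine–lithium exchange outruns attack on the carbamate at −78 °C, the hindered aryllithium adds 1,2 to the C-1 carbonyl of 6 (C-4 is shielded by the peri-methoxy group and deactivated by its donation), and the tertiary alkoxide is trapped as the acetate, the new carbinol centre being a mixture that is erased in step 18.

Step 12
Reactants: 7 resorcinol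
Product: 21 3-methoxyphenol
Conditions: MeI (1.0 equiv), K2CO3 (1.0 equiv), acetone, reflux
Reagents that add atoms: iodomethane, CI
Why: This is a statistical mono-Williamson methylation with one equivalent of MeI, and the monoether is separated from resorcinol and the diether by extraction and distillation.

Step 13
Reactants: 21 3-methoxyphenol
Product: 22 1-isopropoxy-3-methoxybenzene
Conditions: 2-bromopropane (1.5 equiv), K2CO3 (1.5 equiv), DMF, 70 °C
Reagents that add atoms: 2-bromopropane, CC(C)Br
Why: Williamson ether synthesis on the remaining phenol installs the bulky, acid-stable group that later steers the ring closure.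

Step 14
Reactants: 22 1-isopropoxy-3-methoxybenzene, 6 5-methoxy-7-methylnaphthalene-1,4-dione
Product: 25 4-(2-isopropoxy-6-methoxyphenyl)-8-methoxy-6-methylnaphthalen-1-ol, via aryllithium 23 (not isolated), via lithium quinolate 24 (not isolated)
Conditions: n-BuLi (1.1 equiv), THF, 0 °C → rt; add to 6 (1.1 equiv), THF, −78 °C; AcOH, Zn dust, rt
Reagents that add atoms: none
Why: Directed ortho-metalation takes the proton between the two alkoxy groups, the 1,2-addition follows the carbonyl preference of step 11, and zinc in acetic acid expels the tertiary oxygen of the p-quinol (reductive aromatisation) to give the 4-aryl-1-naphthol.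

Step 15
Reactants: 25 4-(2-isopropoxy-6-methoxyphenyl)-8-methoxy-6-methylnaphthalen-1-ol
Product: 27 4-[2-isopropoxy-6-methoxy-4-(4,4,5,5-tetramethyl-1,3,2-dioxaborolan-2-yl)phenyl]-8-methoxy-6-methylnaphthalen-1-ol, via bis-borylated naphthyl ether 26 (not isolated)
Conditions: HBpin (1.1 equiv), THF, rt; then [Ir(OMe)(cod)]2 (2 mol %), dtbpy (4 mol %), B2pin2 (1.0 equiv), 60 °C; MeOH
Reagents that add atoms: bis(pinacolato)diboron, CC1(C)OB(OC1(C)C)B1OC(C)(C)C(C)(C)O1
Why: The phenol is masked in the flask as its O-boryl ether, sterically controlled iridium-catalysed C–H borylation then takes the only C–H bond flanked by two hydrogens (para to the biaryl bond), and methanol frees the naphthol again.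

Step 16
Reactants: 27 4-[2-isopropoxy-6-methoxy-4-(4,4,5,5-tetramethyl-1,3,2-dioxaborolan-2-yl)phenyl]-8-methoxy-6-methylnaphthalen-1-ol, 10 3-methylbut-3-en-2-one
Product: 28 (R)-4-[4-(4-hydroxy-5-methoxy-7-methylnaphthalen-1-yl)-3-isopropoxy-5-methoxyphenyl]-3-methylbutan-2-one
Conditions: [Rh(OH)(binap)]2 (2.5 mol %, ligand enantiomer chosen for (R)-28), 10 (2.5 equiv), 2-methoxyphenol (1.0 equiv), H2O (2 equiv), dioxane, 45 °C, argon
Reagents that add atoms: none
Why: Proposed new method: as in step 6, arylrhodation of the alpha-methyl enone gives an oxa-pi-allyl rhodium enolate that is protonated at carbon within the BINAP pocket to set the R centre, the non-oxidative and near-neutral medium sparing the free naphthol; the closest known reaction type is rhodium-catalysed conjugate addition with enantioselective protonation of alpha-substituted acrylates, not yet shown for alpha-alkyl vinyl ketones.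

Step 17
Reactants: 28 (R)-4-[4-(4-hydroxy-5-methoxy-7-methylnaphthalen-1-yl)-3-isopropoxy-5-methoxyphenyl]-3-methylbutan-2-one
Product: 31 4-[(R)-6-isopropoxy-8-methoxy-1,3-dimethyl-3,4-dihydroisoquinolin-7-yl]-8-methoxy-6-methylnaphthalen-1-ol, via oxime O-sulfonic acid 29 (not isolated), via nitrilium hydrogensulfate 30 (not isolated)
Conditions: H2NOSO3H (1.2 equiv), 4 Å sieves, (CF3)2CHOH, 0 → 45 °C; aq NaHCO3
Reagents that add atoms: hydroxylamine-O-sulfonic acid, NOS(=O)(=O)O
Why: The same Beckmann 1,2-shift with retention delivers the nitrilium ion, which closes ortho to the small methoxy group and para to the isopropoxy group because the isopropyl group, pushed outward by the neighbouring naphthyl, blocks the other ortho carbon.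

Step 18
Reactants: 20 tert-butyl (1R,3R)-5-(1-acetoxy-5-methoxy-7-methyl-4-oxo-1,4-dihydronaphthalen-1-yl)-6,8-diisopropoxy-1,3-dimethyl-3,4-dihydroisoquinoline-2(1H)-carboxylate, 31 4-[(R)-6-isopropoxy-8-methoxy-1,3-dimethyl-3,4-dihydroisoquinolin-7-yl]-8-methoxy-6-methylnaphthalen-1-ol
Product: 33 N-Boc-tri-O-isopropylkorundamine A, via naphthoxenium acetate 32 (not isolated)
Conditions: 31 (1.0 equiv), CF3CO2H (1.05 equiv), then 20 (1.1 equiv), (CF3)2CHOH, 0 °C → rt, argon; aq NaHCO3
Reagents that add atoms: none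
Why: Proposed new method: the doubly benzylic quinol acetate ionises in the fluoroalcohol to an aryl-stabilised 1-naphthoxenium ion with positive charge at C-2 and C-4, C-4 is blocked, so the free ortho carbon of naphthol 31 (its imine parked as the iminium salt, and C-7 of the electrophile shielded by two isopropoxy groups) attacks C-2 and tautomerisation gives the unsymmetrical binaphthol at the right oxidation level with no oxidant and hence no homodimer pathway; the closest known reaction types are the acid-promoted arylation of quinone monoacetals by electron-rich arenes and the solvolysis of 4-aryl quinol esters to aryloxenium ions.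

Step 19
Reactants: 33 N-Boc-tri-O-isopropylkorundamine A
Product: 34 korundamine A
Conditions: BCl3 (12 equiv), CH2Cl2, −78 → 0 °C; MeOH; aq NaHCO3, argon
Reagents that add atoms: none
Why: Lewis acid ether cleavage with BCl3 removes the secondary isopropyl aryl ethers and the tert-butyl carbamate through cation-like pathways well below the temperature at which aryl methyl ethers react, and no stereocentre is touched.

## Compound list

1 | methyl 3-methylbut-2-enoate | COC(=O)C=C(C)C | starting material
2 | [(1-methoxy-3-methylbuta-1,3-dien-1-yl)oxy]trimethylsilane | COC(O[Si](C)(C)C)=CC(C)=C | intermediate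
3 | 1,4-benzoquinone | O=C1C=CC(=O)C=C1 | starting material
4 | 5-methoxy-7-methyl-5-(trimethylsilyloxy)-4a,5,8,8a-tetrahydronaphthalene-1,4-dione | COC1(O[Si](C)(C)C)C=C(C)CC2C1C(=O)C=CC2=O | intermediate
5 | 5-hydroxy-7-methylnaphthalene-1,4-dione | Cc1cc(O)c2C(=O)C=CC(=O)c2c1 | intermediate
6 | 5-methoxy-7-methylnaphthalene-1,4-dione | COc1cc(C)cc2C(=O)C=CC(=O)c12 | intermediate
7 | resorcinol | Oc1cccc(O)c1 | starting material
8 | 1,3-diisopropoxybenzene | CC(C)Oc1cccc(OC(C)C)c1 | intermediate
9 | 2-(3,5-diisopropoxyphenyl)-4,4,5,5-tetramethyl-1,3,2-dioxaborolane | CC(C)Oc1cc(OC(C)C)cc(B2OC(C)(C)C(C)(C)O2)c1 | intermediate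
10 | 3-methylbut-3-en-2-one | CC(=C)C(C)=O | starting material
11 | (R)-4-(3,5-diisopropoxyphenyl)-3-methylbutan-2-one | CC(C)Oc1cc(OC(C)C)cc(C[C@@H](C)C(C)=O)c1 | intermediate
12 | (E)-oxime O-sulfonic acid of 11 | CC(C)Oc1cc(OC(C)C)cc(C[C@@H](C)/C(C)=N/OS(=O)(=O)O)c1 | intermediate
13 | N-[(R)-1-(3,5-diisopropoxyphenyl)propan-2-yl]acetonitrilium hydrogensulfate | CC(C)Oc1cc(OC(C)C)cc(C[C@@H](C)[N+]#CC)c1.OS(=O)(=O)[O-] | intermediate
14 | (R)-6,8-diisopropoxy-1,3-dimethyl-3,4-dihydroisoquinoline | CC(C)Oc1cc(OC(C)C)c2c(c1)C[C@@H](C)N=C2C | intermediate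
15 | (1R,3R)-6,8-diisopropoxy-1,3-dimethyl-1,2,3,4-tetrahydroisoquinoline | CC(C)Oc1cc(OC(C)C)c2c(c1)C[C@@H](C)N[C@@H]2C | intermediate
16 | tert-butyl (1R,3R)-6,8-diisopropoxy-1,3-dimethyl-3,4-dihydroisoquinoline-2(1H)-carboxylate | CC(C)Oc1cc(OC(C)C)c2c(c1)C[C@@H](C)N(C(=O)OC(C)(C)C)[C@@H]2C | intermediate
17 | tert-butyl (1R,3R)-5-bromo-6,8-diisopropoxy-1,3-dimethyl-3,4-dihydroisoquinoline-2(1H)-carboxylate | CC(C)Oc1cc(OC(C)C)c2c(c1Br)C[C@@H](C)N(C(=O)OC(C)(C)C)[C@@H]2C | intermediate
18 | 5-lithio derivative of 16 | CC(C)Oc1cc(OC(C)C)c2c(c1[Li])C[C@@H](C)N(C(=O)OC(C)(C)C)[C@@H]2C | intermediate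
19 | lithium alkoxide of the quinol from 18 and 6 (both epimers at the carbinol carbon) | CC(C)Oc1cc(OC(C)C)c2c(c1C3([O-])C=CC(=O)c4c(OC)cc(C)cc34)C[C@@H](C)N(C(=O)OC(C)(C)C)[C@@H]2C.[Li+] | intermediate
20 | tert-butyl (1R,3R)-5-(1-acetoxy-5-methoxy-7-methyl-4-oxo-1,4-dihydronaphthalen-1-yl)-6,8-diisopropoxy-1,3-dimethyl-3,4-dihydroisoquinoline-2(1H)-carboxylate (both epimers at the acetoxy carbon) | CC(C)Oc1cc(OC(C)C)c2c(c1C3(OC(C)=O)C=CC(=O)c4c(OC)cc(C)cc34)C[C@@H](C)N(C(=O)OC(C)(C)C)[C@@H]2C | intermediate
21 | 3-methoxyphenol | COc1cccc(O)c1 | intermediate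
22 | 1-isopropoxy-3-methoxybenzene | COc1cccc(OC(C)C)c1 | intermediate
23 | (2-isopropoxy-6-methoxyphenyl)lithium | COc1cccc(OC(C)C)c1[Li] | intermediate
24 | lithium 1-(2-isopropoxy-6-methoxyphenyl)-5-methoxy-7-methyl-4-oxo-1,4-dihydronaphthalen-1-olate (racemic) | COc1cccc(OC(C)C)c1C2([O-])C=CC(=O)c3c(OC)cc(C)cc23.[Li+] | intermediate
25 | 4-(2-isopropoxy-6-methoxyphenyl)-8-methoxy-6-methylnaphthalen-1-ol | COc1cccc(OC(C)C)c1-c2ccc(O)c3c(OC)cc(C)cc23 | intermediate
26 | O-boryl ether of 27 | COc1cc(B2OC(C)(C)C(C)(C)O2)cc(OC(C)C)c1-c3ccc(OB4OC(C)(C)C(C)(C)O4)c5c(OC)cc(C)cc35 | intermediate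
27 | 4-[2-isopropoxy-6-methoxy-4-(4,4,5,5-tetramethyl-1,3,2-dioxaborolan-2-yl)phenyl]-8-methoxy-6-methylnaphthalen-1-ol | COc1cc(B2OC(C)(C)C(C)(C)O2)cc(OC(C)C)c1-c3ccc(O)c4c(OC)cc(C)cc34 | intermediate
28 | (R)-4-[4-(4-hydroxy-5-methoxy-7-methylnaphthalen-1-yl)-3-isopropoxy-5-methoxyphenyl]-3-methylbutan-2-one | COc1cc(C[C@@H](C)C(C)=O)cc(OC(C)C)c1-c2ccc(O)c3c(OC)cc(C)cc23 | intermediate
29 | (E)-oxime O-sulfonic acid of 28 | COc1cc(C[C@@H](C)/C(C)=N/OS(=O)(=O)O)cc(OC(C)C)c1-c2ccc(O)c3c(OC)cc(C)cc23 | intermediate
30 | nitrilium hydrogensulfate from 29 | COc1cc(C[C@@H](C)[N+]#CC)cc(OC(C)C)c1-c2ccc(O)c3c(OC)cc(C)cc23.OS(=O)(=O)[O-] | intermediate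
31 | 4-[(R)-6-isopropoxy-8-methoxy-1,3-dimethyl-3,4-dihydroisoquinolin-7-yl]-8-methoxy-6-methylnaphthalen-1-ol | COc1c2c(cc(OC(C)C)c1-c3ccc(O)c4c(OC)cc(C)cc34)C[C@@H](C)N=C2C | intermediate
32 | 4-aryl-1-naphthoxenium acetate ion pair from 20 | CC(C)Oc1cc(OC(C)C)c2c(c1[C+]3C=CC(=O)c4c(OC)cc(C)cc34)C[C@@H](C)N(C(=O)OC(C)(C)C)[C@@H]2C.CC(=O)[O-] | intermediate
33 | N-Boc-tri-O-isopropylkorundamine A | COc1c2c(cc(OC(C)C)c1-c1cc(-c3cc(-c4c(OC(C)C)cc(OC(C)C)c5c4C[C@@H](C)N(C(=O)OC(C)(C)C)[C@@H]5C)c4cc(C)cc(OC)c4c3O)c(O)c3c(OC)cc(C)cc13)C[C@@H](C)N=C2C | intermediate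
34 | korundamine A | COc1c2c(cc(O)c1-c1cc(-c3cc(-c4c(O)cc(O)c5c4C[C@@H](C)N[C@@H]5C)c4cc(C)cc(OC)c4c3O)c(O)c3c(OC)cc(C)cc13)C[C@@H](C)N=C2C | target

## Step count and risks

Total steps: 19.

Longest linear sequence: 10 steps (7 → 8 → 9 → 11 → 14 → 15 → 16 → 17 → 20 → 33 → 34).

**Step 6 (new).**
- Risk: C–C bond formation is safe, but the enolate may be protonated outside the chiral pocket and give low ee.
- Fallback (known chemistry), setting out from 10 and 9 and returning at 11:
  - Bromine adds to 10 in CH2Cl2 at 0 °C to give 3,4-dibromo-3-methylbutan-2-one F1.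
  - Et3N eliminates HBr from F1 to give (E)-4-bromo-3-methylbut-3-en-2-one F2.
  - Suzuki–Miyaura coupling of F2 with 9 (Pd(PPh3)4, K2CO3, dioxane/H2O, 60 °C) gives, with retention of geometry, (E)-4-(3,5-diisopropoxyphenyl)-3-methylbut-3-en-2-one F3.
  - Asymmetric hydrogenation of this trisubstituted alpha-methyl enone with [Ir(cod)(tBu-PHOX)][B(C6H3(CF3)2)4] under H2 (50 bar, toluene; ligand antipode chosen for R) sets the stereocentre and gives 11.

**Step 16 (new).**
- Risk: the same uncertainty in ee applies, and it is aggravated by the free naphthol acting as a second proton donor.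
- Fallback (known chemistry), setting out from 27 and returning at 28:
  - The bromoenone F2 made as above is coupled with 27 under the same non-oxidative Suzuki–Miyaura conditions, which a free naphthol tolerates. This gives (E)-4-[4-(4-hydroxy-5-methoxy-7-methylnaphthalen-1-yl)-3-isopropoxy-5-methoxyphenyl]-3-methylbut-3-en-2-one F4.
  - The same iridium–phosphinooxazoline hydrogenation converts F4 into 28.

**Step 18 (new).**
- Risk: the cation may undergo a dienone–phenol aryl shift. Electron transfer from 31 may also lead to radical pairs and a statistical mixture of dimers.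
- Fallback (known chemistry), setting out from 20 and returning at 33:
  - Zinc in acetic acid reduces the quinol acetate to tert-butyl (1R,3R)-5-(4-hydroxy-5-methoxy-7-methylnaphthalen-1-yl)-6,8-diisopropoxy-1,3-dimethyl-3,4-dihydroisoquinoline-2(1H)-carboxylate F5.
  - An equimolar mixture of F5 and 31 is oxidised with Ag2O (CHCl3, trace Et3N), the oxidative phenolic coupling used for the michellamine dimers. This gives the violet cross-coupled 6′,6″-binaphthylidene-5′,5″-dione F6.
  - F6 is obtained in at most half of the material and is separated from the two symmetrical dimers.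
  - Aqueous Na2S2O4, which leaves the imine alone, reduces F6 to 33.

Further compounds
F1 | step 6 | 3,4-dibromo-3-methylbutan-2-one | CC(=O)C(C)(Br)CBr
F2 | step 6 | (E)-4-bromo-3-methylbut-3-en-2-one | CC(=O)/C(C)=C/Br
F3 | step 6 | (E)-4-(3,5-diisopropoxyphenyl)-3-methylbut-3-en-2-one | CC(C)Oc1cc(OC(C)C)cc(/C=C(\C)C(C)=O)c1
F4 | step 16 | (E)-4-[4-(4-hydroxy-5-methoxy-7-methylnaphthalen-1-yl)-3-isopropoxy-5-methoxyphenyl]-3-methylbut-3-en-2-one | COc1cc(/C=C(\C)C(C)=O)cc(OC(C)C)c1-c2ccc(O)c3c(OC)cc(C)cc23
F5 | step 18 | tert-butyl (1R,3R)-5-(4-hydroxy-5-methoxy-7-methylnaphthalen-1-yl)-6,8-diisopropoxy-1,3-dimethyl-3,4-dihydroisoquinoline-2(1H)-carboxylate | CC(C)Oc1cc(OC(C)C)c2c(c1-c3ccc(O)c4c(OC)cc(C)cc34)C[C@@H](C)N(C(=O)OC(C)(C)C)[C@@H]2C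
F6 | step 18 | cross-coupled 6′,6″-binaphthylidene-5′,5″-dione of F5 and 31 | COc1c2c(cc(OC(C)C)c1C3=CC(=C4C=C(c5c(OC(C)C)cc(OC(C)C)c6c5C[C@@H](C)N(C(=O)OC(C)(C)C)[C@@H]6C)c7cc(C)cc(OC)c7C4=O)C(=O)c8c(OC)cc(C)cc38)C[C@@H](C)N=C2C
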